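At early times the runs show nothing: their first readings come at 2.00 min in the spring run and 5.00 min in the autumn run, while one question stands at 0.50 s.

| flask | substrate | remark | time |
|---|---|---|---|
| spring | 0.0010 M | run made earlier |  |
| autumn | 0.0040 M | run made earlier |  |
| flask | 0.0020 M |  | 30 min |

- spring (time / min: isomer of the product / %, target / %): 2.00: 28, 70; 6.00: 27, 70; 10.0: 31, 74; 15.0: 27, 70; 20.0: 27, 69; 30.0: 28, 73; 40.0: 28, 67
- autumn (time / min: isomer of the product / %, target / %): 5.00: 4, 93; 10.0: 9, 95; 15.0: 10, 96; 20.0: 5, 93; 25.0: 5, 92; 30.0: 7, 91; 40.0: 8, 94

(standard deviation of a reading: 2 percentage points)

- target is meant together with its crystals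
- solid, in amounts per volume of the solution: crystals
- the numbers in the tables scatter with a standard deviation of 2 percentage points
- steps thought possible: substrate -> intermediate A; intermediate A <-> intermediate B; intermediate B <-> target; target <-> isomer of the product; crystals <-> target

* share of isomer of the product in isomer of the product plus target at 0.50 s
* share of isomer of the product in isomer of the product plus target at 30 min
* which of isomer of the product and target there is more of at 30 min

The spring table is flat within the scatter of 2 percentage points: isomer of the product reads 28 % at 2.00 min and 28 % at 40.0 min. So the step between target and isomer of the product is taken here as at equilibrium, and the question becomes where the charge can go. The autumn charge is 4.00 times the spring charge, but the mean concentration of isomer of the product hardly moves: 0.280 mM in spring and 0.274 mM in autumn. Since target is counted with its crystals, this reads as dissolved target held at its solubility, with the extra charge going to crystals: thermodynamic, not kinetic, control. The mean of the two, 0.277 mM, is read as the isomer ceiling, the concentration of isomer of the product standing over crystals; as a reading, it carries the scatter of the tables.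

The flask's charge of 0.0020 M exceeds the spring charge, so crystals are expected in it too. The ceiling then gives isomer of the product at 13.9 % of the flask's charge at 30 min; with the rest of the charge reckoned as target, that is also the asked share, with target ahead. At 0.50 s it gives no number, since no reading stands that early.

The forecast, “This fits dissolved target capped by saturation”, gave 3 % at 0.50 s, 14 % at 30 min and target ahead. The flask gives 9.86 % at 0.50 s, 13.7 % at 30 min and target ahead.

    substrate → intermediate A (k = 0.380 /s)
    intermediate A ⇌ intermediate B (K = 7.90, k = 5.80 /s)
    intermediate B ⇌ target (K = 1.90, k = 4.60 /s)
    target ⇌ isomer of the product (K = 6.60, k = 0.710 /s)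
    crystals ⇌ target, rate k5*(cs5 - [target]) while solid is left; crystals form when [target] > cs5 (solubility = 0.0410 mM, k = 5.10 /s)

In the flask, the relaxation half-life of dissolved target and isomer of the product by their step alone is 0.848 s, short against the 30 min of the run, and isomer of the product stands at 13.5 % after 3.00 min as after 30.0 min. The ceiling over the flask's charge gives 13.9 % of the charge against 13.5 % found, and over the charge of 8.0 × 10⁻⁴ M of substrate in a neighbour flask it gives 34.6 % of that charge against 33.8 % there.

The readings are simulated for an exercise, and the scatter is random.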